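With atom labels ring A = C1 (bears the exocyclic CH2), C2, C3, C4 (Br), C5 (CMe2), C6 (spiro) and ring B = C6, C7, C8, C9 (Me, Cl), C10 (Br), C11, the plan removes C9 and its methyl group from ring B. Since C9 is flanked by the C8 methylene and by C10, ring B traces back to a spiro cyclopentanone (carbonyl = C10) and diazoethane. The insertion makes C8–C9 and C9–C10 in one operation, expands ring B to six members and leaves a C10 ketone as the handle for both halogens. Its precursor is the (5R,9R)-bromo methylidene spiro[4.5]decan-2-one 14, assembled by [3+2] cycloaddition onto an enantioenriched ring A enone.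

Key step: step 9

Remark: compound names carry their own systematic locants, while C-labels in the text are those of the first paragraph; diazoethane 15 is not sold and is assumed to be generated just before use from commercial N-ethyl-N-nitrosourea (aq. KOH, Et2O, 0 °C), which is not counted as a step.

Step 1
Reactants: 1 prenol (3-methylbut-2-en-1-ol)
Product: 2 (2R)-2-bromo-3-chloro-3-methylbutan-1-ol
Conditions: NBS, ClTi(OiPr)3, chiral tridentate Schiff-base ligand (20 mol %), hexanes, −20 °C
Reagents that add atoms: N-bromosuccinimide, O=C1CCC(=O)N1Br; chlorotitanium triisopropoxide ClTi(OiPr)3, CC(C)O[Ti](Cl)(OC(C)C)OC(C)C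
Why: Catalytic enantioselective bromochlorination of an allylic alcohol, in which the ligand-bound titanium alkoxide of prenol takes Br+ from NBS on one alkene face and chloride opens the bromonium ion anti at the tertiary carbon (Markovnikov), so that the ligand enantiomer chosen sets the only C–Br stereocentre as R.

Step 2
Reactants: 2 (2R)-2-bromo-3-chloro-3-methylbutan-1-ol
Product: 3 (2R)-2-bromo-3-chloro-3-methylbutyl trifluoromethanesulfonate
Conditions: Tf2O, 2,6-lutidine, CH2Cl2, −78 °C
Reagents that add atoms: trifluoromethanesulfonic anhydride, O=S(=O)(OS(=O)(=O)C(F)(F)F)C(F)(F)F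
Why: Standard O-sulfonylation of a primary alcohol, in which the neighbouring halogens inductively retard ionisation so that the primary triflate survives a cold work-up and can be used directly.

Step 3
Reactants: 3 (2R)-2-bromo-3-chloro-3-methylbutyl trifluoromethanesulfonate; 4 allyl acetoacetate
Product: 6 allyl (6R)-6-bromo-7-chloro-7-methyl-3-oxooctanoate, via allyl acetoacetate dianion 5 (not isolated)
Conditions: 4, LiN(iPr)2 (2.1 equiv), THF, −78 → 0 °C; then 3, −78 → −30 °C; aq. NH4Cl
Reagents that add atoms: none
Why: γ-Alkylation of an acetoacetate dianion, in which the more basic terminal carbon of 5 displaces the primary triflate by SN2 at low temperature faster than it can dehydrohalogenate the secondary bromide or the tertiary chloride, the stereocentre being untouched.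

Step 4
Reactants: 6 allyl (6R)-6-bromo-7-chloro-7-methyl-3-oxooctanoate
Product: 7 allyl (3R)-3-bromo-2,2-dimethyl-6-oxocyclohexane-1-carboxylate (C1 epimers and enol form)
Conditions: (CF3)2CHOH, 23 °C
Reagents that add atoms: none
Why: Solvolytic bromonium cyclisation, in which the ionising non-nucleophilic solvent lets the tertiary chloride leave with anchimeric help from the vicinal bromine and the enol carbon of the β-keto ester opens the bromonium ion at its tertiary carbon (6-endo), so that bromine never leaves its carbon and the R configuration is carried over.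

Step 5
Reactants: 7 allyl (3R)-3-bromo-2,2-dimethyl-6-oxocyclohexane-1-carboxylate
Product: 9 (4R)-4-bromo-3,3-dimethyl-2-methylidenecyclohexan-1-one, via β-keto acid 8 (not isolated)
Conditions: Pd(PPh3)4 (5 mol %), morpholine (1.3 equiv), THF, 0 → 23 °C; then 37 % aq. CH2O, AcOH, 23 °C
Reagents that add atoms: formaldehyde, C=O
Why: Tsuji–Trost deallylation with zerovalent palladium and morpholine as allyl acceptor frees the β-keto acid 8, whose α-carbon then undergoes a Mannich reaction with the formaldehyde-derived iminium ion and decarboxylative elimination of the amine, which places the methylidene group only at the carboxyl-bearing carbon.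

Step 6
Reactants: 9 (4R)-4-bromo-3,3-dimethyl-2-methylidenecyclohexan-1-one; 10 2-[(trimethylsilyl)methyl]allyl acetate
Product: 11 (5S,9R)-9-bromo-10,10-dimethyl-2-methylidenespiro[4.5]decan-6-one
Conditions: Pd(OAc)2 (5 mol %), P(OiPr)3 (30 mol %), 10 (1.5 equiv), THF, 65 °C
Reagents that add atoms: none
Why: Palladium-catalysed trimethylenemethane [3+2] cycloaddition, in which the zwitterionic trimethylenemethane complex of zerovalent palladium (formed in situ from Pd(OAc)2 and the phosphite) adds to the exocyclic CH2 (C7) of the s-cis enone and the resulting C6 enolate closes 5-exo onto the π-allyl terminus, forming C6–C11 axially on the half-chair that keeps the C4 bromide equatorial and anti to the pseudo-axial C5 methyl, so that C11 ends up trans to bromine (5S).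

Step 7
Reactants: 11 (5S,9R)-9-bromo-10,10-dimethyl-2-methylidenespiro[4.5]decan-6-one
Product: 12 (5R,9R)-9-bromo-10,10-dimethyl-2,6-dimethylidenespiro[4.5]decane
Conditions: Cp2TiMe2 (3 equiv), toluene, 75 °C, dark
Reagents that add atoms: dimethyltitanocene Cp2TiMe2, C[Ti](C)(C1C=CC=C1)C1C=CC=C1
Why: Petasis methylenation, in which thermally generated Cp2Ti=CH2 is non-basic and small enough to convert the hindered, enolisable C1 ketone into the exocyclic alkene through an oxatitanacyclobutane without touching the alkyl bromide or the existing alkene.

Step 8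
Reactants: 12 (5R,9R)-9-bromo-10,10-dimethyl-2,6-dimethylidenespiro[4.5]decane
Product: 14 (5R,9R)-9-bromo-10,10-dimethyl-6-methylidenespiro[4.5]decan-2-one, via diol 13 (not isolated)
Conditions: OsO4 (2 mol %), NMO (1.05 equiv), acetone/H2O, 0 °C; then NaIO4, THF/H2O, 23 °C
Reagents that add atoms: osmium tetroxide OsO4 (catalytic oxygen carrier), O=[Os](=O)(=O)=O; N-methylmorpholine N-oxide, C[N+]1([O-])CCOCC1
Why: Catalytic OsO4/NMO dihydroxylation followed by periodate glycol cleavage (a two-stage Lemieux–Johnson-type cleavage), in which osmylation should discriminate sterically between the two 1,1-disubstituted alkenes, taking the cyclopentylidene CH2 flanked by two methylene groups well before the C1 methylidene wedged against the quaternary C6/C5 pair, after which diol 13 is cut to the C10 ketone.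

Step 9
Reactants: 14 (5R,9R)-9-bromo-10,10-dimethyl-6-methylidenespiro[4.5]decan-2-one; 15 diazoethane
Product: 16 (6R,10R)-10-bromo-3,11,11-trimethyl-7-methylidenespiro[5.5]undecan-2-one (both C3 epimers)
Conditions: Sc(OTf)3 (10 mol %), 15 (1.5 equiv, Et2O solution), toluene, −78 °C
Reagents that add atoms: none
Why: Sc(OTf)3 activates the C10 carbonyl, the nucleophilic carbon of diazoethane adds to it, and in the resulting β-oxido diazonium betaine the ring bond C10–C8 shifts to the new carbon as N2 leaves, which forms C9–C10 and C8–C9 in one event. The closest known reaction type is the Lewis-acid-catalysed one-carbon homologation of cycloalkanones with substituted diazoalkanes (a Tiffeneau–Demjanov-type ring expansion). Ring B is not closed by a cyclisation but enlarged from five to six members by this 1,2-alkyl shift, and relief of cyclopentanone eclipsing strain makes the initial addition fast. The new C9 stereocentre is not controlled, which is harmless because it is α to the ketone, epimerisable and erased in step 10, while C4 and C6 are untouched. The step needs migration of C8 and not of C11, and the substrate favours this because C11 is neopentyl, bonded to the spiro carbon C6 that is flanked by the C5 gem-dimethyl carbon and by C1, so the betaine rotamer that would align C10–C11 anti to the departing nitrogen presses the diazoethane methyl group and the scandium alkoxide against ring A. Chemoselectivity follows from the cyclopentanone being the only carbonyl, from the alkene and the secondary bromide being inert to the catalyst, and from the α-branched cyclohexanone product being too hindered to be homologated again at −78 °C.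

Step 10
Reactants: 16 (6R,10R)-10-bromo-3,11,11-trimethyl-7-methylidenespiro[5.5]undecan-2-one
Product: 17 (6R,10R)-10-bromo-3,11,11-trimethyl-7-methylidenespiro[5.5]undec-2-en-2-yl trifluoromethanesulfonate
Conditions: Tf2O, 2,6-di-tert-butyl-4-methylpyridine, CH2Cl2, 0 → 23 °C
Reagents that add atoms: trifluoromethanesulfonic anhydride, O=S(=O)(OS(=O)(=O)C(F)(F)F)C(F)(F)F
Why: Enol triflate formation from a ketone with Tf2O and a hindered pyridine, in which deprotonation of the O-triflyl oxocarbenium ion should favour the tetrasubstituted C9=C10 enol triflate over the C10=C11 isomer whose double bond would abut the spiro centre, both C9 epimers of 16 converging on 17.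

Step 11
Reactants: 17 (6R,10R)-10-bromo-3,11,11-trimethyl-7-methylidenespiro[5.5]undec-2-en-2-yl trifluoromethanesulfonate
Product: 18 (6R,10R)-10-bromo-3,11,11-trimethyl-7-methylidenespiro[5.5]undec-2-ene
Conditions: Pd(OAc)2 (5 mol %), PPh3 (10 mol %), HCO2H, n-Bu3N, DMF, 60 °C
Reagents that add atoms: none
Why: Palladium-catalysed formate reduction of a vinyl triflate, in which zerovalent palladium formed in situ inserts into the C–OTf bond and formate delivers hydride with loss of CO2, while the neopentyl-type secondary bromide does not undergo oxidative addition with this PPh3-ligated catalyst.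

Step 12
Reactants: 18 (6R,10R)-10-bromo-3,11,11-trimethyl-7-methylidenespiro[5.5]undec-2-ene
Product: 19 (2R,3S,6R,10R)-10-bromo-2,3-epoxy-3,11,11-trimethyl-7-methylidenespiro[5.5]undecane (oxygen on the ring B face syn to C5)
Conditions: D-fructose-derived Shi ketone (30 mol %), KHSO5 (as 2KHSO5·KHSO4·K2SO4), K2CO3, n-Bu4NHSO4, MeCN/CH2(OMe)2, aq. Na2B4O7 buffer, 0 °C
Reagents that add atoms: potassium peroxymonosulfate KHSO5, [K+].[O-]S(=O)(=O)OO
Why: Shi asymmetric epoxidation, in which the chiral dioxirane formed from the ketone and KHSO5 reacts with the electron-rich trisubstituted C9=C10 alkene in preference to the hindered 1,1-disubstituted C1 methylidene and, through its spiro transition state, should deliver oxygen to the C9 Si/C10 Re face (the ring B face syn to C5), setting both epoxide carbons under reagent control.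

Step 13
Reactants: 19 (2R,3S,6R,10R)-10-bromo-2,3-epoxy-3,11,11-trimethyl-7-methylidenespiro[5.5]undecane
Product: 20 (2R,3R,6R,10R)-10-bromo-3-chloro-3,11,11-trimethyl-7-methylidenespiro[5.5]undecan-2-ol
Conditions: HCl (1 M in Et2O, 1.5 equiv), CH2Cl2, −78 → −40 °C
Reagents that add atoms: hydrogen chloride, Cl
Why: Acid-mediated Markovnikov opening of a trisubstituted epoxide, in which chloride attacks the protonated epoxide at the tertiary carbon C9 anti to the departing oxygen, so that C9 is inverted and the C10 hydroxyl keeps its configuration trans to chlorine, while at this temperature the hindered exocyclic alkene should not be protonated.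

Step 14
Reactants: 20 (2R,3R,6R,10R)-10-bromo-3-chloro-3,11,11-trimethyl-7-methylidenespiro[5.5]undecan-2-ol
Product: 22 (2S,3R,6R,10R)-2,10-dibromo-3-chloro-3,11,11-trimethyl-7-methylidenespiro[5.5]undecane (the target), via secondary triflate 21 (not isolated)
Conditions: Tf2O, 2,6-di-tert-butyl-4-methylpyridine, CH2Cl2, −40 °C; then n-Bu4NBr (3 equiv), toluene, −20 → 23 °C
Reagents that add atoms: tetrabutylammonium bromide, CCCC[N+](CCCC)(CCCC)CCCC.[Br-]
Why: Two-stage SN2 bromination, in which the hindered C10 alcohol becomes the triflate 21, a very good leaving group whose ionisation is held back by the β-chlorine, and bromide displaces it from the rear with inversion, so that bromine arrives cis to the C9 chlorine (2S).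

Compound list
1 | prenol (3-methylbut-2-en-1-ol) | CC(C)=CCO | starting material
2 | (2R)-2-bromo-3-chloro-3-methylbutan-1-ol | OC[C@@H](Br)C(C)(C)Cl | intermediate
3 | (2R)-2-bromo-3-chloro-3-methylbutyl trifluoromethanesulfonate | O=S(=O)(OC[C@@H](Br)C(C)(C)Cl)C(F)(F)F | intermediate
4 | allyl acetoacetate | CC(=O)CC(=O)OCC=C | starting material
5 | dilithium dianion (bis-enolate) of allyl acetoacetate | [Li+].[Li+].C=C([O-])C=C([O-])OCC=C | intermediate (not isolated)
6 | allyl (6R)-6-bromo-7-chloro-7-methyl-3-oxooctanoate | C=CCOC(=O)CC(=O)CC[C@@H](Br)C(C)(C)Cl | intermediate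
7 | allyl (3R)-3-bromo-2,2-dimethyl-6-oxocyclohexane-1-carboxylate (C1 epimers, enolisable) | C=CCOC(=O)C1C(=O)CC[C@@H](Br)C1(C)C | intermediate
8 | (3R)-3-bromo-2,2-dimethyl-6-oxocyclohexane-1-carboxylic acid | OC(=O)C1C(=O)CC[C@@H](Br)C1(C)C | intermediate (not isolated)
9 | (4R)-4-bromo-3,3-dimethyl-2-methylidenecyclohexan-1-one | C=C1C(=O)CC[C@@H](Br)C1(C)C | intermediate
10 | 2-[(trimethylsilyl)methyl]allyl acetate | CC(=O)OCC(=C)C[Si](C)(C)C | starting material
11 | (5S,9R)-9-bromo-10,10-dimethyl-2-methylidenespiro[4.5]decan-6-one | O=C1CC[C@@H](Br)C(C)(C)[C@@]12CCC(=C)C2 | intermediate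
12 | (5R,9R)-9-bromo-10,10-dimethyl-2,6-dimethylidenespiro[4.5]decane | C=C1CC[C@@H](Br)C(C)(C)[C@@]12CCC(=C)C2 | intermediate
13 | (5R,9R)-9-bromo-2-(hydroxymethyl)-10,10-dimethyl-6-methylidenespiro[4.5]decan-2-ol (either C2 epimer) | C=C1CC[C@@H](Br)C(C)(C)[C@@]12CCC(O)(CO)C2 | intermediate (not isolated)
14 | (5R,9R)-9-bromo-10,10-dimethyl-6-methylidenespiro[4.5]decan-2-one | C=C1CC[C@@H](Br)C(C)(C)[C@@]12CCC(=O)C2 | intermediate
15 | diazoethane (generated fresh from N-ethyl-N-nitrosourea) | CC=[N+]=[N-] | starting material
16 | (6R,10R)-10-bromo-3,11,11-trimethyl-7-methylidenespiro[5.5]undecan-2-one (both C3 epimers) | C=C1CC[C@@H](Br)C(C)(C)[C@@]12CCC(C)C(=O)C2 | intermediate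
17 | (6R,10R)-10-bromo-3,11,11-trimethyl-7-methylidenespiro[5.5]undec-2-en-2-yl trifluoromethanesulfonate | C=C1CC[C@@H](Br)C(C)(C)[C@@]12CCC(C)=C(OS(=O)(=O)C(F)(F)F)C2 | intermediate
18 | (6R,10R)-10-bromo-3,11,11-trimethyl-7-methylidenespiro[5.5]undec-2-ene | C=C1CC[C@@H](Br)C(C)(C)[C@@]12CCC(C)=CC2 | intermediate
19 | (2R,3S,6R,10R)-10-bromo-2,3-epoxy-3,11,11-trimethyl-7-methylidenespiro[5.5]undecane | C=C1CC[C@@H](Br)C(C)(C)[C@@]12CC[C@]3(C)O[C@@H]3C2 | intermediate
20 | (2R,3R,6R,10R)-10-bromo-3-chloro-3,11,11-trimethyl-7-methylidenespiro[5.5]undecan-2-ol | C=C1CC[C@@H](Br)C(C)(C)[C@@]12CC[C@@](C)(Cl)[C@H](O)C2 | intermediate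
21 | (2R,3R,6R,10R)-10-bromo-3-chloro-3,11,11-trimethyl-7-methylidenespiro[5.5]undecan-2-yl trifluoromethanesulfonate | C=C1CC[C@@H](Br)C(C)(C)[C@@]12CC[C@@](C)(Cl)[C@H](OS(=O)(=O)C(F)(F)F)C2 | intermediate (not isolated)
22 | (2S,3R,6R,10R)-2,10-dibromo-3-chloro-3,11,11-trimethyl-7-methylidenespiro[5.5]undecane | C=C1CC[C@@H](Br)C(C)(C)[C@@]12CC[C@@](C)(Cl)[C@@H](Br)C2 | target

Total step count: 14. Longest linear sequence: 14 steps, from prenol 1 to 22.

Steps most likely to fail

1. Step 9. The 1,2-shift may be taken by the wrong ring bond (C10–C11 in place of C10–C8), which would insert the methyl-bearing carbon on the spiro side, or the betaine may collapse to a spiro epoxide without rearranging. The fallback sets out from enone 9 and comes back at alkene 18. A Me2AlCl-promoted Diels–Alder reaction of 9 with isoprene (CH2Cl2, −78 → −20 °C) should add the diene to the exocyclic alkene with para orientation, on the face anti to the pseudo-axial C5 methyl. This would give (6S,10R)-10-bromo-3,11,11-trimethylspiro[5.5]undec-2-en-7-one F1, in which ring B already carries the C9=C10 alkene. Methylenation of its ring A ketone with Cp2TiMe2, as in step 7, then gives 18, so ring B comes from a [4+2] cycloaddition and no ring enlargement is needed.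

2. Step 14. At the neopentyl-type secondary carbon C10, E2 loss of the triflate toward C11, or participation of the C9 chlorine (chloronium ion, leading to retention or a 1,2-chlorine shift), may outrun backside attack by bromide. The fallback sets out from alkene 18 and comes back at 22. PhSeCl (CH2Cl2, −78 → 23 °C, equilibrating conditions) should add anti across C9=C10 to give the Markovnikov adduct (2R,3R,6R,10R)-10-bromo-3-chloro-3,11,11-trimethyl-7-methylidene-2-(phenylselanyl)spiro[5.5]undecane F2, with chlorine on C9 and selenium on C10. Br2 (CH2Cl2, −78 → 0 °C) then turns the selenide into its tetravalent selenium dibromide, a far better nucleofuge than a sulfonate, which bromide displaces with inversion at C10 to give 22 directly. In this variant the ring B face is chosen by the substrate under thermodynamic control, and steps 12 to 14 are bypassed.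

3. Step 6. Proton transfer from the enolisable C2 methylene of 9 may quench the basic trimethylenemethane–palladium zwitterion, or ring closure at the congested C6 enolate may be slower than its protonation, so that open-chain adducts form. The fallback sets out from 9 and comes back at 11. TiCl4-mediated Hosomi–Sakurai conjugate addition of 2-(chloromethyl)-3-(trimethylsilyl)prop-1-ene (CH2Cl2, −78 °C) to the exocyclic CH2 of 9 should give (4R)-4-bromo-2-[3-(chloromethyl)but-3-en-1-yl]-3,3-dimethylcyclohexan-1-one F3. KOtBu (t-BuOH/THF, 0 → 23 °C) then equilibrates the enolates, and the more substituted C6 enolate closes the methylenecyclopentane by intramolecular SN2 alkylation (5-exo-tet). This gives 11 with the same axial approach anti to the C5 methyl.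

Further compounds
F1 | step 9 | (6S,10R)-10-bromo-3,11,11-trimethylspiro[5.5]undec-2-en-7-one | O=C1CC[C@@H](Br)C(C)(C)[C@@]12CCC(C)=CC2
F2 | step 14 | (2R,3R,6R,10R)-10-bromo-3-chloro-3,11,11-trimethyl-7-methylidene-2-(phenylselanyl)spiro[5.5]undecane | C=C1CC[C@@H](Br)C(C)(C)[C@@]12CC[C@@](C)(Cl)[C@H]([Se]c3ccccc3)C2
F3 | step 6 | (4R)-4-bromo-2-[3-(chloromethyl)but-3-en-1-yl]-3,3-dimethylcyclohexan-1-one (either C2 epimer) | O=C1CC[C@@H](Br)C(C)(C)C1CCC(=C)CCl
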